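The numbers in the tables come from a simulation on assumed constants; the scatter is artificial.

Set Monday's and Friday's runs side by side and ask how much the second catalyst has taken from the intermediate by the last reading. The four new flasks keep the charges of those runs and change the second catalyst.

| setting | Monday's | Friday's | maple | alder | cedar | oak |
|---|---|---|---|---|---|---|
| starting material | 10 mM | 10 mM | 10 mM | 10 mM | 10 mM | 10 mM |
| coupling partner | 9 mM | 9 mM | 9.00 mM | 9.00 mM | 9.00 mM | 9.00 mM |
| free catalyst | 0.20 mM | 0.20 mM | 0.20 mM | 0.20 mM | 0.20 mM | 0.20 mM |
| second catalyst | 7.9 µM | 64 µM | 6.0 µM | 12 µM | 25 µM | 50 µM |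
| remark | run made earlier | run made earlier |  |  |  |  |
| time |  |  | 15 min | 15 min | 15 min | 15 min |

| run | time / min | intermediate / % | product / % |
|---|---|---|---|
| Monday's | 1.33 | 3.8 | 0 |
| Monday's | 3.00 | 7.7 | 0 |
| Monday's | 6.00 | 13.9 | 0 |
| Monday's | 15.0 | 26.6 | 0.3 |
| Friday's | 1.33 | 3.6 | 0 |
| Friday's | 3.00 | 7.5 | 0.2 |
| Friday's | 6.00 | 13.7 | 0.9 |
| Friday's | 15.0 | 24.9 | 2.8 |

(standard deviation of a reading: 0.3 percentage points)

* amount of intermediate at the end, in percent of the starting material charged for maple, alder, cedar, oak, in this order
* how that number moves from the first to the last of them (hardly changes / rises all the way / falls all the way / rises, then falls / falls, then rises)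

- the numbers in the tables scatter with a standard deviation of 0.3 percentage points
- "hardly changes" means that all values lie within two and a half points (for a concentration: within two and a half percent of the largest)

I went two ways. The first reads the intermediate itself: it stood at 26.6% on Monday and 24.9% on Friday, with the second catalyst at 7.9 µM and 64 µM. That slope, 0.303 /mM, makes a fall of 1.3 percentage points from maple to oak.

The second way reads the product, which appeared with a lag, so I took it to come from the intermediate. I called the drain the share of the starting material found as product at that last reading, per unit of second catalyst. Friday's run gives 0.438 /mM. Monday's gives 0.380 /mM from a reading of 0.3% with a scatter of 0.3 points, which is weak support, but I treated the product as first order in the second catalyst at this charge and time. Intermediate plus product, averaged over the two runs, is 27.3%. Taking the drain from that gave me 27.0%, 26.8%, 26.2% and 25.1%, a fall of 1.9 points.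

The drain is steeper than the first slope, so I looked for the cheat. The sums of intermediate and product were 7.70% and 7.70% at 3.00 min, but 26.9% and 27.7% at 15.0 min. That gap of 0.8 points is close to what separates the two ways, and it is built from four readings, each scattering by 0.3 points. The first way carries the gap into its slope, so I kept the second. A fall of 1.9 points, or the first way's figure, stands against a margin of 2.5 points, so my word was "hardly changes".

The forecast gave 26.7%, 26.5%, 26.1% and 25.3%, hardly changes, in its words “drifting slightly down”.

    starting material + free catalyst ⇌ free catalyst + intermediate (K = 1.40, k = 2.30 /M/s)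
    coupling partner + second catalyst + intermediate → second catalyst + product (k = 770 /M²/s)
    coupling partner ⇌ dormant form (K = 1.10, k = 0.00280 /s)
    intermediate → decomposed reagent (k = 1.60 × 10⁻⁴ /s)

The flasks gave 27.3%, 27.0%, 26.5% and 25.5%, hardly changes, a fall of 1.8 points against the 1.9 points from the drain. Starting material stood at 70.1% in maple and 69.9% in oak at the end. The drain times oak's 50 µM gives 2.19% of product, and oak held 2.41% at 15.0 min.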